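## Retrosynthetic overview

1. Target ⇐ desilylation, lactam C=O → CH2, hydrogenation of a ring C=C(CO2Me) and N-methoxycarbonylation of a bridged pentacyclic lactam.
2. Bridged lactam ⇐ one palladium/CO domino on a spiro[pyrrolidine–cyclohexene]. Its substrate carries, cis-1,4 to the pyrrolidine N–H, a quaternary carbon with an N-(2-bromophenyl) amide and a 1-(methoxycarbonyl)vinyl group. The domino forms the indoline ring, then the eight-membered ring through the amide N–C(=O) bond (this carbonyl is the later NCH2).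
3. Enabling feature: the NCH2 carbon of the eight-membered ring is β to indoline C3, a quaternary carbon (aryl, CO2Me, spiro C2) without hydrogen. Carbopalladation at C3 therefore leaves a CH2–Pd that cannot eliminate and takes up CO. C2 and the amine-bearing spiro carbon are 1,4 on the six-membered carbocycle, which folds to a boat.
4. N-aryl quaternary carbon ⇐ [3,3] shift of an allylic N-aryl trifluoroacetimidate (1,3-chirality transfer from a ring carbinol) ⇐ Luche reduction ⇐ Stille coupling of the enol triflate of a 2-(methoxycarbonyl)cyclohexane-1,3-dione ⇐ Claisen cyclisation ⇐ Roskamp homologation.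
5. Spiro carbon ⇐ Fráter–Seebach allylation of (3R)-N-Boc-3-hydroxyproline methyl ester, the only purchased stereocentre. Ring order: pyrrolidine (bought), cyclohexene, then indoline and eight-membered ring together.

Key step: step 14

Assumption: methyl (2S,3R)-N-Boc-3-hydroxyprolinate is taken as a commercial building block; only its C3 configuration is used, so the (2R,3R) isomer would serve equally.

Locants of the spiro intermediates follow 1-azaspiro[4.5]decane: N1, C4 (silyloxy carbon), C5 (spiro), C6 (former proline carboxyl carbon), C7 (ester-bearing), C8 (future indoline C2).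

## Route

Step 1
Reactants: 1 1-tert-butyl 2-methyl (2S,3R)-3-hydroxypyrrolidine-1,2-dicarboxylate
Product: 2 1-tert-butyl 2-methyl (2S,3R)-2-allyl-3-hydroxypyrrolidine-1,2-dicarboxylate (allyl trans to OH)
Conditions: LiN(iPr)2 (2.3 equiv), THF, −78 → −30 °C; allyl bromide, DMPU, −78 → −20 °C
Reagents that add atoms: allyl bromide, C=CCBr
Why: Fráter–Seebach alkylation of the β-hydroxy ester dianion; the electrophile should enter the enolate face anti to the C3 alkoxide, so allyl ends trans to O and the ester cis, which sets the future spiro carbon from the purchased carbinol centre (the original C2 configuration is erased).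

Step 2
Reactants: 2 1-tert-butyl 2-methyl (2S,3R)-2-allyl-3-hydroxypyrrolidine-1,2-dicarboxylate
Product: 3 1-tert-butyl 2-methyl (2S,3R)-2-allyl-3-(tert-butyldimethylsilyloxy)pyrrolidine-1,2-dicarboxylate
Conditions: TBSOTf, 2,6-lutidine, CH2Cl2, 0 °C
Reagents that add atoms: tert-butyldimethylsilyl triflate, CC(C)(C)[Si](C)(C)OS(=O)(=O)C(F)(F)F
Why: Silyl triflate/lutidine silylation of the hindered secondary alcohol; the ether blocks retro-aldol cleavage and later acylation and adds bulk next to the future ring ketone.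

Step 3
Reactants: 3 1-tert-butyl 2-methyl (2S,3R)-2-allyl-3-(tert-butyldimethylsilyloxy)pyrrolidine-1,2-dicarboxylate
Product: 5 1-tert-butyl 2-methyl (2S,3R)-3-(tert-butyldimethylsilyloxy)-2-(3-hydroxypropyl)pyrrolidine-1,2-dicarboxylate, via alkylborane 4 (not isolated)
Conditions: 9-BBN, THF, 0 °C → rt; then aq. NaOH, H2O2, 0 °C
Reagents that add atoms: hydrogen peroxide, OO
Why: Anti-Markovnikov hydroboration of the terminal alkene by the bulky borane and oxidation of the C–B bond should leave both esters and the carbamate untouched.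

Step 4
Reactants: 5 1-tert-butyl 2-methyl (2S,3R)-3-(tert-butyldimethylsilyloxy)-2-(3-hydroxypropyl)pyrrolidine-1,2-dicarboxylate
Product: 6 1-tert-butyl 2-methyl (2S,3R)-3-(tert-butyldimethylsilyloxy)-2-(3-oxopropyl)pyrrolidine-1,2-dicarboxylate
Conditions: TEMPO (cat.), PhI(OAc)2, CH2Cl2, rt
Reagents that add atoms: none
Why: Nitroxyl-catalysed alcohol oxidation stops at the aldehyde and tolerates Boc and the silyl ether.

Step 5
Reactants: 6 1-tert-butyl 2-methyl (2S,3R)-3-(tert-butyldimethylsilyloxy)-2-(3-oxopropyl)pyrrolidine-1,2-dicarboxylate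
Product: 7 1-tert-butyl 2-methyl (2S,3R)-3-(tert-butyldimethylsilyloxy)-2-(5-methoxy-3,5-dioxopentyl)pyrrolidine-1,2-dicarboxylate
Conditions: methyl diazoacetate, SnCl2 (10 mol %), CH2Cl2, rt
Reagents that add atoms: methyl diazoacetate, COC(=O)C=[N+]=[N-]
Why: Roskamp reaction; tin-chloride-promoted addition of the diazoacetate to the aldehyde, 1,2-hydride shift and loss of N2 give the β-keto ester directly.

Step 6
Reactants: 7 1-tert-butyl 2-methyl (2S,3R)-3-(tert-butyldimethylsilyloxy)-2-(5-methoxy-3,5-dioxopentyl)pyrrolidine-1,2-dicarboxylate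
Product: 8 1-tert-butyl 7-methyl 4-(tert-butyldimethylsilyloxy)-8-hydroxy-6-oxo-1-azaspiro[4.5]dec-7-ene-1,7-dicarboxylate (enol of the 6,8-dione; 4-OTBS on the C6 side of the pyrrolidine)
Conditions: KOtBu (1.5 equiv), THF, 0 → 45 °C; aq. KHSO4
Reagents that add atoms: none
Why: Intramolecular Claisen (Dieckmann-type) condensation; the β-keto ester carbanion acylates on the non-enolisable proline ester, and six-ring closure is driven by formation of the acidic 2-acyl-1,3-dione enolate.

Step 7
Reactants: 8 1-tert-butyl 7-methyl 4-(tert-butyldimethylsilyloxy)-8-hydroxy-6-oxo-1-azaspiro[4.5]dec-7-ene-1,7-dicarboxylate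
Product: 9 1-tert-butyl 7-methyl 4-(tert-butyldimethylsilyloxy)-6-oxo-8-(trifluoromethylsulfonyloxy)-1-azaspiro[4.5]dec-7-ene-1,7-dicarboxylate
Conditions: Tf2O, iPr2NEt, CH2Cl2, −78 °C
Reagents that add atoms: triflic anhydride, O=S(=O)(OS(=O)(=O)C(F)(F)F)C(F)(F)F
Why: O-sulfonylation of the triketone enolate should occur at the C8 oxygen, remote from the spiro centre, because the C6 oxygen is shielded by N-Boc and OTBS.

Step 8
Reactants: 10 methyl propiolate
Product: 11 methyl 2-(tributylstannyl)acrylate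
Conditions: Bu3SnH, Pd(PPh3)4 (2 mol %), THF, 0 °C → rt
Reagents that add atoms: tributyltin hydride, CCCC[SnH](CCCC)CCCC
Why: Palladium-catalysed syn-hydrostannation of a propiolate places tin on the ester-bearing carbon.

Step 9
Reactants: 9 1-tert-butyl 7-methyl 4-(tert-butyldimethylsilyloxy)-6-oxo-8-(trifluoromethylsulfonyloxy)-1-azaspiro[4.5]dec-7-ene-1,7-dicarboxylate; 11 methyl 2-(tributylstannyl)acrylate
Product: 12 1-tert-butyl 7-methyl 4-(tert-butyldimethylsilyloxy)-8-[1-(methoxycarbonyl)vinyl]-6-oxo-1-azaspiro[4.5]dec-7-ene-1,7-dicarboxylate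
Conditions: Pd(PPh3)4 (5 mol %), CuCl, LiCl, DMSO, 50 °C
Reagents that add atoms: none
Why: Stille coupling of the activated β-triflyloxy enone with the α-stannyl acrylate; copper and chloride speed transmetalation at the hindered tin centre, and fluoride is avoided to keep the silyl ether.

Step 10
Reactants: 12 1-tert-butyl 7-methyl 4-(tert-butyldimethylsilyloxy)-8-[1-(methoxycarbonyl)vinyl]-6-oxo-1-azaspiro[4.5]dec-7-ene-1,7-dicarboxylate
Product: 13 1-tert-butyl 7-methyl 4-(tert-butyldimethylsilyloxy)-6-hydroxy-8-[1-(methoxycarbonyl)vinyl]-1-azaspiro[4.5]dec-7-ene-1,7-dicarboxylate (6-OH cis to C4 and trans to N1 about C5–C6)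
Conditions: NaBH4, CeCl3·7H2O, MeOH, −78 °C
Reagents that add atoms: none
Why: Luche 1,2-reduction of the enone carbonyl; hydride should enter from the N1 face, opposite the C4–OTBS group that lies over the carbonyl, so the new C6–O bond is cis to C4.

Step 11
Reactants: 14 2-bromoaniline
Product: 15 N-(2-bromophenyl)-2,2,2-trifluoroacetimidoyl chloride
Conditions: CF3CO2H, PPh3, CCl4, Et3N, reflux
Reagents that add atoms: trifluoroacetic acid, OC(=O)C(F)(F)F; carbon tetrachloride, ClC(Cl)(Cl)Cl
Why: One-pot Appel-type amide formation and chlorodehydration of the trifluoroacetanilide give the imidoyl chloride.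

Step 12
Reactants: 13 1-tert-butyl 7-methyl 4-(tert-butyldimethylsilyloxy)-6-hydroxy-8-[1-(methoxycarbonyl)vinyl]-1-azaspiro[4.5]dec-7-ene-1,7-dicarboxylate; 15 N-(2-bromophenyl)-2,2,2-trifluoroacetimidoyl chloride
Product: 17 1-tert-butyl 7-methyl 8-[N-(2-bromophenyl)-2,2,2-trifluoroacetamido]-4-(tert-butyldimethylsilyloxy)-8-[1-(methoxycarbonyl)vinyl]-1-azaspiro[4.5]dec-6-ene-1,7-dicarboxylate (amide N on C8 cis to C4; vinyl group cis to N1), via allylic imidate 16 (not isolated)
Conditions: NaH, THF, 0 °C; then xylenes, K2CO3, 135 °C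
Reagents that add atoms: none
Why: Overman-type [3,3] sigmatropic rearrangement of the allylic N-aryl trifluoroacetimidate; the shift is suprafacial, so nitrogen should arrive at C8 on the face that oxygen leaves at C6 (cis to C4, trans to N1), which sets the aza-quaternary centre and moves the double bond to C6=C7.

Step 13
Reactants: 17 1-tert-butyl 7-methyl 8-[N-(2-bromophenyl)-2,2,2-trifluoroacetamido]-4-(tert-butyldimethylsilyloxy)-8-[1-(methoxycarbonyl)vinyl]-1-azaspiro[4.5]dec-6-ene-1,7-dicarboxylate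
Product: 19 methyl 8-[N-(2-bromophenyl)-2,2,2-trifluoroacetamido]-4-(tert-butyldimethylsilyloxy)-8-[1-(methoxycarbonyl)vinyl]-1-azaspiro[4.5]dec-6-ene-7-carboxylate (free N1–H), via silyl carbamate 18 (not isolated)
Conditions: TMSOTf, 2,6-lutidine, CH2Cl2, 0 °C; then MeOH
Reagents that add atoms: none
Why: Silyl-triflate cleavage of the tert-butyl carbamate (loss of isobutene, then methanolysis and decarboxylation of the silyl carbamate) should spare the secondary TBS ether, the trifluoroacetamide and both acrylate units; the amine is used at once.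

Step 14
Reactants: 19 methyl 8-[N-(2-bromophenyl)-2,2,2-trifluoroacetamido]-4-(tert-butyldimethylsilyloxy)-8-[1-(methoxycarbonyl)vinyl]-1-azaspiro[4.5]dec-6-ene-7-carboxylate
Product: 20 bridged pentacyclic lactam: the target skeleton with C=O at the CH2 next to the pyrrolidine N, a C=C between the CO2Me-bearing ring carbon and its CH neighbour, COCF3 on the indoline N and OTBS on the carbinol carbon
Conditions: Pd(OAc)2 (10 mol %), P(o-tol)3 (25 mol %), Et3N (3 equiv), CO (1 atm), toluene/MeCN 4:1, 90 °C, 0.005 M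
Reagents that add atoms: carbon monoxide, [C-]#[O+]
Why: Zerovalent palladium inserts into the C–Br bond and 5-exo-trig syn-carbopalladation of the 1,1-disubstituted acrylate (aryl to the ester-bearing carbon) closes the indoline and leaves a neopentyl CH2–Pd that has no β-hydrogen. That alkylpalladium takes up CO, and the acylpalladium is captured by the pyrrolidine N–H, which forms the amide bond and closes the eight-membered lactam bridge (8-exo-trig at the acyl carbon) across the cyclohexene boat. The closest known reaction type is the domino Heck cyclisation/aminocarbonylation of N-(2-haloaryl) allylamine and acrylamide derivatives, here with the amine in the same molecule. The new quaternary centre (indoline C3) is controlled by the adjacent aza-quaternary spiro carbon: the palladium-bearing CH2 terminus should go over the flat C=C(CO2Me) side of the cyclohexene and the acrylate ester over the CH2CH2 side, which also keeps the two ester dipoles apart. The step needs carbopalladation to outrun CO insertion into the aryl–Pd bond (1 atm CO, fast 5-exo closure) and amide formation to outrun acylpalladation of the ring enoate or intermolecular capture. The cis-1,4 placement of the acrylate-bearing carbon and the amine fixed in step 12, together with high dilution, should secure the ring closure.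

Step 15
Reactants: 20 bridged N-trifluoroacetyl lactam
Product: 21 N–H indoline lactam (20 without the COCF3 group)
Conditions: K2CO3, MeOH, rt
Reagents that add atoms: none
Why: Methanolysis of the twisted, electron-poor N-aryl trifluoroacetamide should be much faster than attack at the lactam or the esters, and the hindered ring enoate should not add methoxide.

Step 16
Reactants: 21 N–H indoline lactam
Product: 22 N-methoxycarbonyl indoline lactam (unsaturated, O-TBS)
Conditions: NaH, THF, 0 °C; ClCO2Me, 0 °C → rt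
Reagents that add atoms: methyl chloroformate, COC(=O)Cl
Why: Deprotonation of the indoline N–H and acylation with the chloroformate; no enolisable ester α-hydrogen is present at this stage (quaternary C3, sp2 ring carbon), so the strong base cannot epimerise or condense.

Step 17
Reactants: 22 N-methoxycarbonyl indoline lactam
Product: 23 saturated lactam (CH(CO2Me)–CH2 in the carbocycle; CO2Me syn to the lactam bridge)
Conditions: H2 (3 atm), 10% Pd/C, EtOAc, rt
Reagents that add atoms: none
Why: Heterogeneous hydrogenation should add H2 syn to the trisubstituted enoate from the face of the CH2CH2 bridge, the other face being covered by the four-atom lactam bridge; this places CO2Me syn to that bridge, as in the target.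

Step 18
Reactants: 23 saturated lactam
Product: 24 O-TBS ether of the target
Conditions: Zn(OAc)2 (10 mol %), (EtO)3SiH, THF, 40 °C
Reagents that add atoms: none
Why: Zinc-catalysed hydrosilylation reduces the tertiary lactam C=O to CH2 chemoselectively in the presence of esters and the carbamate, under neutral conditions that should not epimerise the CH(CO2Me) centre.

Step 19
Reactants: 24 O-TBS ether of the target
Product: 25 target, CNP0144467.2
Conditions: HF·pyridine, THF, 0 °C → rt
Reagents that add atoms: none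
Why: Fluoride cleavage of the silyl ether under acidic buffering, again without a base that could epimerise the ester-bearing CH.

## Compound list

1 | 1-tert-butyl 2-methyl (2S,3R)-3-hydroxypyrrolidine-1,2-dicarboxylate | COC(=O)[C@@H]1[C@H](O)CCN1C(=O)OC(C)(C)C | starting material
2 | 1-tert-butyl 2-methyl (2S,3R)-2-allyl-3-hydroxypyrrolidine-1,2-dicarboxylate | COC(=O)[C@]1(CC=C)[C@H](O)CCN1C(=O)OC(C)(C)C | intermediate
3 | 1-tert-butyl 2-methyl (2S,3R)-2-allyl-3-(tert-butyldimethylsilyloxy)pyrrolidine-1,2-dicarboxylate | COC(=O)[C@]1(CC=C)[C@H](O[Si](C)(C)C(C)(C)C)CCN1C(=O)OC(C)(C)C | intermediate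
4 | B-alkyl-9-borabicyclo[3.3.1]nonane adduct of 3 (boron on the terminal carbon) | COC(=O)[C@]1(CCCB2C3CCCC2CCC3)[C@H](O[Si](C)(C)C(C)(C)C)CCN1C(=O)OC(C)(C)C | intermediate
5 | 1-tert-butyl 2-methyl (2S,3R)-3-(tert-butyldimethylsilyloxy)-2-(3-hydroxypropyl)pyrrolidine-1,2-dicarboxylate | COC(=O)[C@]1(CCCO)[C@H](O[Si](C)(C)C(C)(C)C)CCN1C(=O)OC(C)(C)C | intermediate
6 | 1-tert-butyl 2-methyl (2S,3R)-3-(tert-butyldimethylsilyloxy)-2-(3-oxopropyl)pyrrolidine-1,2-dicarboxylate | COC(=O)[C@]1(CCC=O)[C@H](O[Si](C)(C)C(C)(C)C)CCN1C(=O)OC(C)(C)C | intermediate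
7 | 1-tert-butyl 2-methyl (2S,3R)-3-(tert-butyldimethylsilyloxy)-2-(5-methoxy-3,5-dioxopentyl)pyrrolidine-1,2-dicarboxylate | COC(=O)[C@]1(CCC(=O)CC(=O)OC)[C@H](O[Si](C)(C)C(C)(C)C)CCN1C(=O)OC(C)(C)C | intermediate
8 | 1-tert-butyl 7-methyl 4-(tert-butyldimethylsilyloxy)-8-hydroxy-6-oxo-1-azaspiro[4.5]dec-7-ene-1,7-dicarboxylate (enol form; 4-OTBS on the C6 side) | COC(=O)C1=C(O)CC[C@]2(C1=O)N(C(=O)OC(C)(C)C)CC[C@H]2O[Si](C)(C)C(C)(C)C | intermediate
9 | 8-enol triflate of 8 | COC(=O)C1=C(OS(=O)(=O)C(F)(F)F)CC[C@]2(C1=O)N(C(=O)OC(C)(C)C)CC[C@H]2O[Si](C)(C)C(C)(C)C | intermediate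
10 | methyl propiolate | C#CC(=O)OC | starting material
11 | methyl 2-(tributylstannyl)acrylate | C=C(C(=O)OC)[Sn](CCCC)(CCCC)CCCC | intermediate
12 | 1-tert-butyl 7-methyl 4-(tert-butyldimethylsilyloxy)-8-[1-(methoxycarbonyl)vinyl]-6-oxo-1-azaspiro[4.5]dec-7-ene-1,7-dicarboxylate | COC(=O)C1=C(C(=C)C(=O)OC)CC[C@]2(C1=O)N(C(=O)OC(C)(C)C)CC[C@H]2O[Si](C)(C)C(C)(C)C | intermediate
13 | 6-hydroxy analogue of 12 (6-OH cis to C4, trans to N1) | COC(=O)C1=C(C(=C)C(=O)OC)CC[C@]2([C@@H]1O)N(C(=O)OC(C)(C)C)CC[C@H]2O[Si](C)(C)C(C)(C)C | intermediate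
14 | 2-bromoaniline | Nc1ccccc1Br | starting material
15 | N-(2-bromophenyl)-2,2,2-trifluoroacetimidoyl chloride | FC(F)(F)C(Cl)=Nc1ccccc1Br | intermediate
16 | 6-O-[N-(2-bromophenyl)trifluoroacetimidoyl] derivative of 13 | COC(=O)C1=C(C(=C)C(=O)OC)CC[C@]2([C@@H]1OC(=Nc1ccccc1Br)C(F)(F)F)N(C(=O)OC(C)(C)C)CC[C@H]2O[Si](C)(C)C(C)(C)C | intermediate
17 | 1-tert-butyl 7-methyl 8-[N-(2-bromophenyl)-2,2,2-trifluoroacetamido]-4-(tert-butyldimethylsilyloxy)-8-[1-(methoxycarbonyl)vinyl]-1-azaspiro[4.5]dec-6-ene-1,7-dicarboxylate | COC(=O)C1=C[C@@]2(CC[C@@]1(C(=C)C(=O)OC)N(C(=O)C(F)(F)F)c1ccccc1Br)N(C(=O)OC(C)(C)C)CC[C@H]2O[Si](C)(C)C(C)(C)C | intermediate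
18 | N1-(trimethylsilyloxycarbonyl) analogue of 17 | COC(=O)C1=C[C@@]2(CC[C@@]1(C(=C)C(=O)OC)N(C(=O)C(F)(F)F)c1ccccc1Br)N(C(=O)O[Si](C)(C)C)CC[C@H]2O[Si](C)(C)C(C)(C)C | intermediate
19 | N1–H amine: methyl 8-[N-(2-bromophenyl)-2,2,2-trifluoroacetamido]-4-(tert-butyldimethylsilyloxy)-8-[1-(methoxycarbonyl)vinyl]-1-azaspiro[4.5]dec-6-ene-7-carboxylate | COC(=O)C1=C[C@@]2(CC[C@@]1(C(=C)C(=O)OC)N(C(=O)C(F)(F)F)c1ccccc1Br)NCC[C@H]2O[Si](C)(C)C(C)(C)C | intermediate
20 | bridged lactam with N–COCF3, ring C=C(CO2Me) and O-TBS | COC(=O)C1=C[C@@]23CC[C@@]14N(C(=O)C(F)(F)F)c1ccccc1[C@@]4(C(=O)OC)CC(=O)N2CC[C@H]3O[Si](C)(C)C(C)(C)C | intermediate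
21 | bridged lactam with indoline N–H | COC(=O)C1=C[C@@]23CC[C@@]14Nc1ccccc1[C@@]4(C(=O)OC)CC(=O)N2CC[C@H]3O[Si](C)(C)C(C)(C)C | intermediate
22 | bridged lactam with indoline N–CO2Me | COC(=O)C1=C[C@@]23CC[C@@]14N(C(=O)OC)c1ccccc1[C@@]4(C(=O)OC)CC(=O)N2CC[C@H]3O[Si](C)(C)C(C)(C)C | intermediate
23 | saturated bridged lactam (CO2Me syn to the lactam bridge) | COC(=O)[C@@H]1C[C@@]23CC[C@@]14N(C(=O)OC)c1ccccc1[C@@]4(C(=O)OC)CC(=O)N2CC[C@H]3O[Si](C)(C)C(C)(C)C | intermediate
24 | O-TBS ether of the target | COC(=O)[C@@H]1C[C@@]23CC[C@@]14N(C(=O)OC)c1ccccc1[C@@]4(C(=O)OC)CCN2CC[C@H]3O[Si](C)(C)C(C)(C)C | intermediate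
25 | CNP0144467.2 | COC(=O)[C@@H]1C[C@@]23CC[C@@]14N(C(=O)OC)c1ccccc1[C@@]4(C(=O)OC)CCN2CC[C@H]3O | target

## Summary and risks

Total step count: 19. Longest linear sequence: 17 steps (1–7, 9, 10, 12–19).

Steps most likely to fail:

Step 14. The acylpalladium may be captured by a second molecule or by the ring enoate before the bridging aminolysis, CO may insert before carbopalladation, or facial selectivity in the carbopalladation may be poor. The fallback sets out from 17 and returns at 20. The same carbopalladation/CO insertion is run on Boc-protected 17 with pentafluorophenol as external nucleophile (Pd(OAc)2, P(o-tol)3, Et3N, CO) to give pentafluorophenyl ester F1. ZnBr2 in CH2Cl2 removes the Boc group to give amino active ester F2. F2 is added slowly to iPr2NEt in warm MeCN and closes the same N–C(=O) bond by classical active-ester lactamisation to give 20.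

Step 12. The allylic imidate may ionise or eliminate to a cyclohexadiene, or the ortho-substituted N-aryl nitrogen may fail to reach the fully substituted alkene terminus. The fallback sets out from 13 and returns at 21. Cl3CCN with catalytic DBU gives trichloroacetimidate F3, which undergoes the Overman rearrangement in hot xylene to trichloroacetamide F4 with the same 1,3-chirality transfer. NaBH4 in EtOH frees primary amine F5. Buchwald–Hartwig coupling with 1-bromo-2-iodobenzene at the C–I bond (Pd2(dba)3, BrettPhos, Cs2CO3, toluene) gives N-(2-bromophenyl)amine F6. ZnBr2 removes Boc to give diamine F7, and the conditions of step 14 applied to F7 give the N–H lactam 21 directly.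

Step 10. Facial selectivity of the hydride addition may be poor, with attack from the C4 face. The fallback sets out from 12 and returns at 13. If the reduction delivers mainly the C6-epimeric alcohol F8, a Mitsunobu reaction (4-nitrobenzoic acid, PPh3, DIAD, toluene) inverts C6 to give 4-nitrobenzoate F9, and K2CO3/MeOH releases 13.

Further compounds
F1 | step 14 | pentafluorophenyl ester (N1-Boc spiro-indoline; CH2CO2C6F5 on indoline C3) | COC(=O)C1=C[C@@]2(CC[C@@]13N(C(=O)C(F)(F)F)c1ccccc1[C@@]3(C(=O)OC)CC(=O)Oc1c(F)c(F)c(F)c(F)c1F)N(C(=O)OC(C)(C)C)CC[C@H]2O[Si](C)(C)C(C)(C)C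
F2 | step 14 | amino pentafluorophenyl ester (F1 without Boc) | COC(=O)C1=C[C@@]2(CC[C@@]13N(C(=O)C(F)(F)F)c1ccccc1[C@@]3(C(=O)OC)CC(=O)Oc1c(F)c(F)c(F)c(F)c1F)NCC[C@H]2O[Si](C)(C)C(C)(C)C
F3 | step 12 | 6-O-trichloroacetimidate of 13 | COC(=O)C1=C(C(=C)C(=O)OC)CC[C@]2([C@@H]1OC(=N)C(Cl)(Cl)Cl)N(C(=O)OC(C)(C)C)CC[C@H]2O[Si](C)(C)C(C)(C)C
F4 | step 12 | 8-trichloroacetamido analogue of 17 | COC(=O)C1=C[C@@]2(CC[C@@]1(C(=C)C(=O)OC)NC(=O)C(Cl)(Cl)Cl)N(C(=O)OC(C)(C)C)CC[C@H]2O[Si](C)(C)C(C)(C)C
F5 | step 12 | 8-amino analogue of 17 | COC(=O)C1=C[C@@]2(CC[C@@]1(C(=C)C(=O)OC)N)N(C(=O)OC(C)(C)C)CC[C@H]2O[Si](C)(C)C(C)(C)C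
F6 | step 12 | 8-(2-bromoanilino) analogue of 17 | COC(=O)C1=C[C@@]2(CC[C@@]1(C(=C)C(=O)OC)Nc1ccccc1Br)N(C(=O)OC(C)(C)C)CC[C@H]2O[Si](C)(C)C(C)(C)C
F7 | step 12 | 8-(2-bromoanilino) N1–H diamine | COC(=O)C1=C[C@@]2(CC[C@@]1(C(=C)C(=O)OC)Nc1ccccc1Br)NCC[C@H]2O[Si](C)(C)C(C)(C)C
F8 | step 10 | C6 epimer of 13 | COC(=O)C1=C(C(=C)C(=O)OC)CC[C@]2([C@H]1O)N(C(=O)OC(C)(C)C)CC[C@H]2O[Si](C)(C)C(C)(C)C
F9 | step 10 | 6-O-(4-nitrobenzoate) of 13 | COC(=O)C1=C(C(=C)C(=O)OC)CC[C@]2([C@@H]1OC(=O)c1ccc(cc1)[N+](=O)[O-])N(C(=O)OC(C)(C)C)CC[C@H]2O[Si](C)(C)C(C)(C)C
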